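**Retrosynthetic overview**
1. The pyranone C ring is the only ring built. It is closed last, by O1–C2 bond formation and dehydrogenation of a 2'-hydroxychalcone (I2/DMSO).
2. The chalcone Cα=Cβ bond is disconnected (Claisen–Schmidt) into 6-hydroxy-2,3-dimethoxyacetophenone (A ring) and 2,3,4,6-tetramethoxybenzaldehyde (B ring).
3. The A-ring ketone comes from commercial 2'-hydroxy-6'-methoxyacetophenone by para-hydroxylation (Elbs), then methylation of the non-chelated OH.
4. The B-ring aldehyde comes from commercial 1,2,3,5-tetramethoxybenzene by Vilsmeier–Haack formylation, where both free positions are equivalent.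
5. Ring order: both benzene rings are bought, and the C ring is formed in the final step.

Assumption: the target SMILES holds no stereocentre and the C2–C1' axis is not configurationally stable, so the compound is achiral and needs no enantiocontrol; 1 and 5 are taken as catalogue chemicals.

**Step 1**
Reactants: 1 2'-hydroxy-6'-methoxyacetophenone
Product: 3 3,6-dihydroxy-2-methoxyacetophenone, via aryl potassium sulfate 2 (not isolated)
Conditions: K2S2O8 (1.1 equiv), aq KOH, 0 °C→rt, 24 h; then conc. HCl, 90 °C, 1 h
Reagents that add atoms: potassium peroxodisulfate, [K+].[K+].[O-]S(=O)(=O)OOS(=O)(=O)[O-]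
Why: Elbs persulfate oxidation, in which the phenolate of 1 attacks the peroxide O–O bond through its free para carbon (C5') to give sulfate ester 2, whose acid hydrolysis (S–O cleavage) unmasks the new OH without touching the ketone or the aryl methyl ether; no stereocentre is formed.

**Step 2**
Reactants: 3 3,6-dihydroxy-2-methoxyacetophenone
Product: 4 6-hydroxy-2,3-dimethoxyacetophenone
Conditions: MeI (1.05 equiv), K2CO3 (1.1 equiv), acetone, reflux, N2, 5 h
Reagents that add atoms: methyl iodide, CI
Why: Williamson ether synthesis under stoichiometric control, where the 6-OH is hydrogen-bonded to the acetyl C=O and poorly nucleophilic, so one equivalent of MeI alkylates only the free 3-OH; no stereocentre is formed.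

**Step 3**
Reactants: 5 1,2,3,5-tetramethoxybenzene
Product: 7 2,3,4,6-tetramethoxybenzaldehyde, via aryl iminium chloride 6 (not isolated)
Conditions: POCl3 (1.3 equiv), DMF, 0 °C→rt, 3 h; then ice–H2O
Reagents that add atoms: N,N-dimethylformamide, CN(C)C=O; water, O
Why: Vilsmeier–Haack formylation (SEAr), where the two free positions of the electron-rich arene 5 are symmetry-equivalent so only one aldehyde can form, and the deactivating iminium group of 6 stops a second formylation; no stereocentre is formed.

**Step 4**
Reactants: 4 6-hydroxy-2,3-dimethoxyacetophenone; 7 2,3,4,6-tetramethoxybenzaldehyde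
Product: 9 (E)-1-(6-hydroxy-2,3-dimethoxyphenyl)-3-(2,3,4,6-tetramethoxyphenyl)prop-2-en-1-one, via aldol adduct 8 (not isolated)
Conditions: KOH (50% aq, 10 equiv), EtOH, rt, 72 h; then 1 M HCl, 0 °C
Reagents that add atoms: none
Why: Claisen–Schmidt (crossed aldol) condensation, where 7 cannot enolise, so the enolate of 4 adds to it and aldol 8 loses water by E1cB to give the thermodynamically favoured E-enone, which erases the carbinol stereocentre of racemic 8.

**Step 5**
Reactants: 9 (E)-1-(6-hydroxy-2,3-dimethoxyphenyl)-3-(2,3,4,6-tetramethoxyphenyl)prop-2-en-1-one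
Product: 11 5,6,2',3',4',6'-hexamethoxyflavone, via flavanone 10 (not isolated)
Conditions: I2 (10 mol %), DMSO, 130 °C, 3 h
Reagents that add atoms: none
Why: I2/DMSO oxidative cyclisation of a 2'-hydroxychalcone, in which 6-endo oxa-Michael addition of the phenol gives racemic flavanone 10 and iodine dehydrogenates C2–C3 while DMSO re-oxidises HI to I2, so the transient C2 stereocentre disappears and the achiral 4-pyranone 11 results.

**Compound list**
1 | 2'-hydroxy-6'-methoxyacetophenone | CC(=O)c1c(O)cccc1OC | starting material
2 | potassium 3-acetyl-4-hydroxy-2-methoxyphenyl sulfate | CC(=O)c1c(O)ccc(OS(=O)(=O)[O-])c1OC.[K+] | intermediate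
3 | 3,6-dihydroxy-2-methoxyacetophenone | CC(=O)c1c(O)ccc(O)c1OC | intermediate
4 | 6-hydroxy-2,3-dimethoxyacetophenone | CC(=O)c1c(O)ccc(OC)c1OC | intermediate
5 | 1,2,3,5-tetramethoxybenzene | COc1cc(OC)c(OC)c(OC)c1 | starting material
6 | N,N-dimethyl-(2,3,4,6-tetramethoxybenzylidene)iminium chloride | C[N+](C)=Cc1c(OC)cc(OC)c(OC)c1OC.[Cl-] | intermediate
7 | 2,3,4,6-tetramethoxybenzaldehyde | O=Cc1c(OC)cc(OC)c(OC)c1OC | intermediate
8 | (±)-3-hydroxy-1-(6-hydroxy-2,3-dimethoxyphenyl)-3-(2,3,4,6-tetramethoxyphenyl)propan-1-one | COc1cc(OC)c(C(O)CC(=O)c2c(O)ccc(OC)c2OC)c(OC)c1OC | intermediate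
9 | (E)-1-(6-hydroxy-2,3-dimethoxyphenyl)-3-(2,3,4,6-tetramethoxyphenyl)prop-2-en-1-one | COc1cc(OC)c(/C=C/C(=O)c2c(O)ccc(OC)c2OC)c(OC)c1OC | intermediate
10 | (±)-5,6,2',3',4',6'-hexamethoxyflavanone | COc1cc(OC)c(C2CC(=O)c3c(OC)c(OC)ccc3O2)c(OC)c1OC | intermediate
11 | 5,6,2',3',4',6'-hexamethoxyflavone (achiral) | COc1cc(OC)c(-c2cc(=O)c3c(OC)c(OC)ccc3o2)c(OC)c1OC | target

**Totals**
Total step count: 5.
Longest linear sequence: 4 steps (1 → 3 → 4 → 9 → 11). Step 3 is a one-step side branch.

**Three steps most likely to fail**

Step 1 (Elbs oxidation). The risk is low conversion and dark over-oxidation products. The fallback sets out from 1 and comes back at 4, skipping 3 and step 2. It replaces attack of the phenolate on persulfate with a hypervalent-iodine dearomatisation.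
- PhI(OAc)2 (2.2 equiv) in MeOH at 0 °C→rt makes methanol add at the free para carbon.
- The first-formed 4 is more easily oxidised than 1, so the reaction is deliberately driven on to the p-quinone monoketal 2-acetyl-3,4,4-trimethoxycyclohexa-2,5-dien-1-one F1.
- Zn dust in AcOH at rt then reductively re-aromatises it with loss of one ketal methoxy group and delivers 4 directly.

Step 4 (Claisen–Schmidt condensation). The risk is that a di-ortho-substituted, very electron-rich aldehyde meets a hindered ketone that is present as its phenolate, so addition is slow and reversible. The fallback sets out from 7, with 4 as partner, and comes back at 11, bypassing 9 and step 5. It forms the C–C bond by acylation at the flavone oxidation level.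
- Pinnick oxidation of 7 (NaClO2, NaH2PO4, 2-methyl-2-butene, t-BuOH/H2O) gives 2,3,4,6-tetramethoxybenzoic acid F2.
- Oxalyl chloride with catalytic DMF in CH2Cl2 gives 2,3,4,6-tetramethoxybenzoyl chloride F3.
- LiHMDS (4 equiv, THF, −78 °C) converts 4 into dilithium 3,4-dimethoxy-2-(1-oxidoethenyl)phenolate F4.
- F4 is C-acylated by the acid chloride to give 1-(6-hydroxy-2,3-dimethoxyphenyl)-3-(2,3,4,6-tetramethoxyphenyl)propane-1,3-dione F5.
- Cyclodehydration with 0.5% H2SO4 in AcOH at 100 °C gives 11.

Step 5 (I2/DMSO). The risks are iodination of the activated C5'–H between two methoxy groups and HI-induced loss of the peri 5-O-methyl group. The fallback sets out from 9 and comes back at 11. It separates ring closure from oxidation and replaces the iodine-mediated dehydrogenation by hydride abstraction, so no electrophilic iodine or HI meets the substrate.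
- 9 is closed with NaOAc in refluxing EtOH to flavanone 10, which is now isolated. The 6'-methoxy group twists the chalcone carbonyl and favours the closed form.
- 10 is dehydrogenated with DDQ (1.5 equiv) in refluxing 1,4-dioxane to 11.
- This detour makes no new compound F0.

**Further compounds**
F1 | step 1 | 2-acetyl-3,4,4-trimethoxycyclohexa-2,5-dien-1-one | CC(=O)C1=C(OC)C(OC)(OC)C=CC1=O
F2 | step 4 | 2,3,4,6-tetramethoxybenzoic acid | OC(=O)c1c(OC)cc(OC)c(OC)c1OC
F3 | step 4 | 2,3,4,6-tetramethoxybenzoyl chloride | ClC(=O)c1c(OC)cc(OC)c(OC)c1OC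
F4 | step 4 | dilithium 3,4-dimethoxy-2-(1-oxidoethenyl)phenolate | [Li+].[Li+].C=C([O-])c1c([O-])ccc(OC)c1OC
F5 | step 4 | 1-(6-hydroxy-2,3-dimethoxyphenyl)-3-(2,3,4,6-tetramethoxyphenyl)propane-1,3-dione | COc1cc(OC)c(C(=O)CC(=O)c2c(O)ccc(OC)c2OC)c(OC)c1OC
F0 | step 5 | none | none
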